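Its constants come from no measurement; no experiment stands behind them.

Colleague, you asked for a quick number on these recipes, and your hunch was that Saturday's wins.

| flask | starting material | coupling partner | free catalyst | time | remark |
|---|---|---|---|---|---|
| Wednesday's | 1.0 mM | 3.00 mM (fed, over 1.0 min) | 20 µM | 2.5 min | all else is in the flask from the start; the feed brings no volume worth counting |
| Saturday's | 1.0 mM | 3.00 mM | 20 µM | 2.5 min | everything together at the start |
| Tuesday's | 1.0 mM (fed, over 1.0 min) | 3.00 mM | 20 µM | 2.5 min | all else is in the flask from the start; the feed brings no volume worth counting |

* the best flask by amount of product, in percent of the starting material charged; "all alike" if 1.5 percentage points covers them all (Wednesday's / Saturday's / Tuesday's / all alike)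
* amount of product at the end, in percent of the starting material charged, Wednesday's
* amount of product at the end, in percent of the starting material charged, Saturday's
* amount of product at the end, in percent of the starting material charged, Tuesday's

- percentages count the starting material that a species holds: one spent catalyst counts as two
- product is meant together with its crystals
- a doubled species enters its step squared and goes two at a time
- solid, in amounts per volume of the solution: crystals
- run time (Wednesday's): 2.5 min

    starting material + free catalyst ⇌ catalyst intermediate A (K1 = 410 M⁻¹, k1 = 40900 M⁻¹ s⁻¹)
    coupling partner + catalyst intermediate A ⇌ catalyst intermediate B (K2 = 111 M⁻¹, k2 = 32100 M⁻¹ s⁻¹)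
    catalyst intermediate B → free catalyst + product (k3 = 7.49 s⁻¹)
    crystals ⇌ product, rate k4*(cs4 - [product]) while solid is left; crystals form when [product] > cs4 (cs4 = 0.036 mM, k4 = 5.05 s⁻¹)
    2 catalyst intermediate A → spent catalyst (k5 = 3280 M⁻¹ s⁻¹)

We follow one molecule of starting material. Bound to free catalyst it becomes catalyst intermediate A, which stands at a fork: it falls back at 99.8 s⁻¹, or it takes up coupling partner to give catalyst intermediate B. Intermediate B gives product at 7.49 s⁻¹ but falls back at 289 s⁻¹. So with the partner at 3.00 mM, intermediate A leaves for good as product at 2.43 s⁻¹, far slower than it falls back. That makes 2.38 % of the visits to intermediate A end in product; we call this share the pass chance.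

Starting material therefore goes at the binding rate times the pass chance. If free catalyst stays at the 64.7 % of its charge that the two equilibria give at the start, this is a pseudo-first-order constant of 0.755 min⁻¹. Over 2.5 min we reckon 84.9 % product for Saturday's, with partner and free catalyst held and no loss to spent catalyst counted. On Wednesday's the partner is still coming in, and on Tuesday's the starting material is, so we charge each feed with half of its feed time. That gives 77.9 % for each, less than Saturday's, and our reckoning cannot part those two.

The forecast names Saturday's as best, with 62 % for Wednesday's, 76 % for Saturday's and 71 % for Tuesday's. It does part the feeds, holding that “feeding the coupling partner is worst because intermediate A builds up with little partner to move it forward”. Its Saturday's number lies below ours.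

The simulation gives Saturday's as best, with 61.4 % for Wednesday's, 76.1 % for Saturday's and 72.0 % for Tuesday's.

So the order and the numbers of the forecast hold, and the pass chance says what they mean for Saturday's flask. Saturday's stands at 76.1 %, and the same run without the falling back of catalyst intermediate A gives 97.1 %, which accounts for 88 % of what is missing. That step shares the work with the falling back of catalyst intermediate B, which runs at 289 s⁻¹ against 7.49 s⁻¹ on to product, and the pass chance holds both. With a pass chance of 2.38 % the flask is slow rather than stopped, and after 25.0 min Saturday's holds 99.3 %.

A neighbour of Saturday's with 0.0080 mM of free catalyst keeps the pass chance and the free share, so the same reckoning gives 53.0 %. That flask gives 47.5 %.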